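The acetophenone ring is cut into a four-carbon and a two-carbon piece. Ring atoms C3, C4 (oxygenated), C5 and C6 (carrying the phenyldecyl chain) are the diene carbons C3 to C6 of a 4-methoxy-6-alkyl-2-pyrone; C1 (acetyl) and C2 (oxygenated) are the two alkyne carbons of a methoxy-substituted butynone. One thermal operation, cycloaddition across the pyrone followed by loss of CO2 from the bridged lactone, forms the C2–C3 and C1–C6 bonds and delivers the benzene ring with all four substituents in place. The diene partner is 4-methoxy-6-(10-phenyldecyl)-2H-pyran-2-one, reached by side-chain alkylation of the purchased 6-methyl pyrone; both methyl ethers fall at the end.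

Key step: step 4

Remark: the O-methyl pyrone, the phenyl Grignard solution and the Weinreb amide of acetic acid are taken as purchased materials, so no step is spent on O-methylation or Grignard formation; the target is achiral, and the only stereocentres in the route belong to transient racemic intermediates.

Step 1
Reactants: 1 phenylmagnesium bromide; 2 1,9-dibromononane
Product: 3 (9-bromononyl)benzene
Conditions: 2 (3 equiv), Li2CuCl4 (3 mol %), THF, −10 °C → rt; excess 2 removed by vacuum distillation
Reagents that add atoms: none
Why: Copper-catalysed cross-coupling of an aryl Grignard reagent with a primary alkyl bromide (Kochi coupling) is reliable, and the threefold excess of the dibromide should hold double arylation down so that the monobromide can be separated from recovered 2.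

Step 2
Reactants: 4 4-methoxy-6-methyl-2H-pyran-2-one; 3 (9-bromononyl)benzene
Product: 6 4-methoxy-6-(10-phenyldecyl)-2H-pyran-2-one, via lithiated pyrone 5 (not isolated)
Conditions: 4 (1.2 equiv), LiN(iPr)2 (1.2 equiv), THF/DMPU, −78 °C; then 3, −78 → −20 °C; NH4Cl aq
Reagents that add atoms: none
Why: A lithium amide removes a proton from the 6-methyl group to give the extended (vinylogous ester) enolate, whose SN2 alkylation at the exocyclic carbon by a primary bromide in the presence of DMPU is established enolate chemistry, and the slight excess of anion over bromide should limit a second alkylation.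

Step 3
Reactants: 7 chloroacetaldehyde dimethyl acetal; 8 N-methoxy-N-methylacetamide
Product: 11 4-methoxybut-3-yn-2-one, via lithium methoxyacetylide 9 (not isolated), via lithium hemiaminal adduct 10 (not isolated)
Conditions: LiNEt2 (3.1 equiv, from Et2NH + n-BuLi), THF, 0 °C; then 8, −78 → −30 °C; inverse quench into cold aq NaH2PO4/Et2O; cold concentration, bulb-to-bulb distillation, stored cold in solution
Reagents that add atoms: none
Why: Double elimination of HCl and methanol from the chloroacetal with three equivalents of lithium amide is the standard entry to lithium alkoxyacetylides, and acylation with a Weinreb amide (Weinreb ketone synthesis) stops at the chelated tetrahedral adduct, so the ynone should be released only in the cold, mildly acidic quench where the amines are protonated and cannot add to it.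

Step 4
Reactants: 6 4-methoxy-6-(10-phenyldecyl)-2H-pyran-2-one; 11 4-methoxybut-3-yn-2-one
Product: 13 1-[2,4-dimethoxy-6-(10-phenyldecyl)phenyl]ethanone, via bridged lactone 12 (not isolated)
Conditions: 11 (3 equiv, in portions), BHT (cat.), toluene, sealed tube, 160 °C
Reagents that add atoms: none
Why: Proposed new method: the pyrone serves as a cyclic diene across its C3 and C6 and the ynone as the two-carbon partner, so a thermal [4+2] cycloaddition should give the 2-oxabicyclo[2.2.2]octadienone 12, which loses CO2 by retro-[4+2] at once because an aromatic ring results. The closest known reaction type is the thermal Diels–Alder/decarboxylation of 2-pyrones, 4-methoxy-6-alkyl ones included, with acetylenic esters and ketones; what is unproven is a 1-alkoxyalkynyl ketone as the two-π-electron partner. The benzene ring is closed by an intermolecular suprafacial six-membered cycloaddition that makes the arene bonds C2–C3 and C1–C6 (probably asynchronously, C2–C3 leading), not by cyclisation of a chain. No stereocentre is created in 13; the two bridgehead centres of 12 arise as a racemate with their relative configuration fixed by the bicycle and are erased on aromatisation. The step needs regiocontrol: pyrone C3, the β-carbon of the enol ether and the more nucleophilic diene terminus, should bond to the methoxy-bearing alkyne carbon, which is the β-carbon of the ynone and its electrophilic terminus, leaving pyrone C6 to pair with the acyl-bearing carbon. A methyl ynol ether has no hydrogen β to oxygen in its alkyl group, so the thermal retro-ene route to a ketene, open to ethyl ynol ethers, is closed.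

Step 5
Reactants: 13 1-[2,4-dimethoxy-6-(10-phenyldecyl)phenyl]ethanone
Product: 15 1-[2,4-dihydroxy-6-(10-phenyldecyl)phenyl]ethanone, via bis(dibromoboryl) ether 14 (not isolated)
Conditions: BBr3 (4 equiv), CH2Cl2, −78 °C → rt; then H2O, 0 °C
Reagents that add atoms: none
Why: Lewis acid-mediated cleavage of aryl methyl ethers (bromide attack on the O-methyl of the boron-complexed ether) is standard for methoxyacetophenones, the ortho ether going first with carbonyl chelation and the para ether with the excess reagent, while the aryl ketone, the alkyl chain and the phenyl ring should be untouched.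

Compound list
1 | phenylmagnesium bromide | Br[Mg]c1ccccc1 | starting material
2 | 1,9-dibromononane | BrCCCCCCCCCBr | starting material
3 | (9-bromononyl)benzene (9-phenylnonyl bromide) | BrCCCCCCCCCc1ccccc1 | intermediate
4 | 4-methoxy-6-methyl-2H-pyran-2-one | COC1=CC(=O)OC(C)=C1 | starting material
5 | 6-(lithiomethyl)-4-methoxy-2H-pyran-2-one (extended enolate, drawn as the C-lithio form) | [Li]CC1=CC(OC)=CC(=O)O1 | intermediate (not isolated)
6 | 4-methoxy-6-(10-phenyldecyl)-2H-pyran-2-one | COC1=CC(=O)OC(CCCCCCCCCCc2ccccc2)=C1 | intermediate
7 | chloroacetaldehyde dimethyl acetal (2-chloro-1,1-dimethoxyethane) | COC(CCl)OC | starting material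
8 | N-methoxy-N-methylacetamide | CC(=O)N(C)OC | starting material
9 | lithium methoxyacetylide | [Li]C#COC | intermediate (not isolated)
10 | lithium 4-methoxy-2-[methoxy(methyl)amino]but-3-yn-2-olate (racemic) | CC(O[Li])(C#COC)N(C)OC | intermediate (not isolated)
11 | 4-methoxybut-3-yn-2-one | COC#CC(C)=O | intermediate
12 | 6-acetyl-5,8-dimethoxy-1-(10-phenyldecyl)-2-oxabicyclo[2.2.2]octa-5,7-dien-3-one (racemic, one enantiomer drawn; bridgehead configurations mutually fixed) | O=C1O[C@]2(CCCCCCCCCCc3ccccc3)C=C(OC)[C@H]1C(OC)=C2C(C)=O | intermediate (not isolated)
13 | 1-[2,4-dimethoxy-6-(10-phenyldecyl)phenyl]ethanone | CC(=O)c1c(OC)cc(OC)cc1CCCCCCCCCCc1ccccc1 | intermediate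
14 | 1-[2,4-bis(dibromoboryloxy)-6-(10-phenyldecyl)phenyl]ethanone | CC(=O)c1c(OB(Br)Br)cc(OB(Br)Br)cc1CCCCCCCCCCc1ccccc1 | intermediate (not isolated)
15 | 1-[2,4-dihydroxy-6-(10-phenyldecyl)phenyl]ethanone | CC(=O)c1c(O)cc(O)cc1CCCCCCCCCCc1ccccc1 | target

Total step count: 5. Longest linear sequence: 4 steps (steps 1, 2, 4, 5); step 3 is a one-step convergent branch.

Steps most likely to fail

Step 4. The moderately reactive pyrone diene may add too slowly, so that thermal oligomerisation of the push–pull alkyne or erosion of regiocontrol wins. The fallback leaves the cycloaddition and uses known arene chemistry. It sets out from bromide 3, which would be converted with magnesium in THF into 9-phenylnonylmagnesium bromide F1. Coupling of F1 with purchased 3,5-dimethoxybenzyl bromide under Li2CuCl4 catalysis would give 1,3-dimethoxy-5-(10-phenyldecyl)benzene F2. Friedel–Crafts acetylation of F2 (acetyl chloride, SnCl4, CH2Cl2, 0 °C) should go to the ring position para to one methoxy group and ortho to the chain, as is usual for 5-alkylresorcinol dimethyl ethers. The far less activated terminal phenyl ring should stay untouched, and the route is rejoined at 13.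

Step 3. The ynone may be lost through conjugate addition of amine or water during the quench, or by evaporation of this small volatile compound on isolation. The fallback sets out from acetal 7 and again generates acetylide 9, but adds acetaldehyde in place of the amide to give racemic 4-methoxybut-3-yn-2-ol F3. Oxidation of F3 with activated MnO2 in CH2Cl2, followed only by filtration and cold concentration, would return to 11 without any aqueous or amine contact of the ynone.

Step 2. Alkylation by the unactivated primary bromide may be incomplete, a second alkylation may occur at the new methylene, or ring lithiation at C3 may compete. The fallback replaces alkylation by the better-precedented aldol reaction of the same anion. Bromide 3 would be oxidised (Kornblum oxidation, DMSO, NaHCO3, 110 °C) to 9-phenylnonanal F4. Addition of lithiated pyrone 5 (from 4) to F4 at −78 °C would give racemic 6-(2-hydroxy-10-phenyldecyl)-4-methoxy-2H-pyran-2-one F5. Mesylation and elimination (MsCl, Et3N, then DBU) would give 4-methoxy-6-[(E)-10-phenyldec-1-enyl]-2H-pyran-2-one F6. Hydrogenation of the exocyclic alkene (H2, Pd/C, EtOAc), which the 4-methoxypyrone ring should survive, rejoins the route at 6.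

Further compounds
F1 | step 4 | 9-phenylnonylmagnesium bromide | Br[Mg]CCCCCCCCCc1ccccc1
F2 | step 4 | 1,3-dimethoxy-5-(10-phenyldecyl)benzene | COc1cc(OC)cc(CCCCCCCCCCc2ccccc2)c1
F3 | step 3 | 4-methoxybut-3-yn-2-ol (racemic) | CC(O)C#COC
F4 | step 2 | 9-phenylnonanal | O=CCCCCCCCCc1ccccc1
F5 | step 2 | 6-(2-hydroxy-10-phenyldecyl)-4-methoxy-2H-pyran-2-one (racemic) | COC1=CC(=O)OC(CC(O)CCCCCCCCc2ccccc2)=C1
F6 | step 2 | 4-methoxy-6-[(E)-10-phenyldec-1-enyl]-2H-pyran-2-one | COC1=CC(=O)OC(/C=C/CCCCCCCCc2ccccc2)=C1
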